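The quinone ring of the target, numbered C1(=O), C2(OAc), C3(aryl), C4(=O), C5(OH), C6(aryl), is twofold symmetric apart from the acetyl group. Two O–C=C–aryl pairs (C2–C3 and C5–C6) sit head to tail on either side of the isolated carbonyl carbons C1 and C4. All four ring bonds to C1 and C4 are therefore disconnected, so that a single light-driven reaction on iron joins two molecules of an aryl ynol ether with two carbonyl ligands and delivers the quinone at its final oxidation level with all ring oxygens installed. The precursor is 4-(ethoxyethynyl)phenyl acetate, whose electron-poor aryl group reinforces the ynol ether polarisation; saponification and one enol acetylation complete the route.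

Key step: step 2

Assumption: the two quinone enol hydroxyls of tetrol 9 are related by symmetry, so acetylation of either one gives the same target; ethoxyacetylene is used as its commercial hexane solution.

Step 1
Reactants: 1 ethoxyacetylene; 2 4-iodophenyl acetate
Product: 5 4-(ethoxyethynyl)phenyl acetate, via lithium ethoxyacetylide 3 (not isolated), via ethoxyethynylzinc chloride 4 (not isolated)
Conditions: 1 (1.3 equiv), n-BuLi, THF, −78 °C; ZnCl2 (1.4 equiv), −78 → 0 °C; 2, Pd(PPh3)4 (3 mol %), THF, rt; NaHCO3 work-up, Et3N-deactivated silica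
Reagents that add atoms: none
Why: Negishi coupling, in which the terminal ynol ether is lithiated, transmetallated to an alkynylzinc chloride that does not attack the aryl ester, and cross-coupled with the aryl iodide under zerovalent palladium, a known way to aryl ethoxyacetylenes that tolerates esters.

Step 2
Reactants: 5 4-(ethoxyethynyl)phenyl acetate (two molecules); 6 pentacarbonyliron
Product: 8 2,5-diethoxy-3,6-bis(4-acetoxyphenyl)-1,4-benzoquinone, via tricarbonyl(quinone)iron complex 7 (not isolated)
Conditions: Fe(CO)5 (0.6 equiv), CO (2 atm), toluene, hν (Pyrex filter, 350–400 nm), 5 °C; then (NH4)2Ce(NO3)6 (3.3 equiv), MeCN–H2O, 0 °C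
Reagents that add atoms: pentacarbonyliron, O=C=[Fe](=C=O)(=C=O)(=C=O)=C=O; carbon monoxide, [C-]#[O+]
Why: Proposed new method: photolytic CO loss from Fe(CO)5 lets one molecule of 5 couple with two carbonyl ligands to a maleoyl ferracycle, Fe–C(=O)–C(OEt)=C(Ar)–C(=O)–Fe, a second molecule of 5 inserts into an iron–acyl bond, and C–C reductive elimination gives the tricarbonyl(η4-quinone)iron complex 7, from which tetravalent cerium releases quinone 8. The closest known reaction type is the light-driven cyclocarbonylation of two dialkylacetylenes with Fe(CO)5 to tricarbonyl(quinone)iron complexes, together with the regioselective union of maleoylcobalt complexes with alkynes; ynol ethers and head-to-tail control on iron are untested. The single six-membered ring closes by reductive elimination from a seven-membered ferracycle, a metal-templated [2+2+1+1] assembly that forms C1–C2, C3–C4, C4–C5 and C6–C1, and no stereocentre is created. Head-to-tail selectivity requires the aryl-bearing, nucleophilic carbon of the second ynol ether to bond to the acyl carbon next to C–OEt, which is the more electrophilic one because the other acyl is the carbonyl end of a vinylogous ester; the electron-poor 4-acetoxyphenyl group leaves the alkyne polarised by the ethoxy oxygen alone, whereas a 4-alkoxyphenyl group would oppose that bias. Double carbonylation is favoured over cyclopentadienone formation by the CO atmosphere and low temperature, and filtered light at 5 °C avoids photo-Fries rearrangement of the aryl acetates and thermal loss of ethylene from the ynol ether.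

Step 3
Reactants: 8 2,5-diethoxy-3,6-bis(4-acetoxyphenyl)-1,4-benzoquinone
Product: 9 atromentin [2,5-dihydroxy-3,6-bis(4-hydroxyphenyl)-1,4-benzoquinone]
Conditions: NaOH (2 M aq, 8 equiv), THF, 0 °C → rt, under Ar; then aq HCl to pH 1, filtration
Reagents that add atoms: sodium hydroxide, [Na+].[OH-]; water, O
Why: Saponification, in which hydroxide cleaves the two aryl acetates and displaces both ethoxy groups of the quinone vinylogous esters by addition–elimination, the hydroxyquinone anion being the thermodynamic sink, so that acidification should precipitate the free tetrol.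

Step 4
Reactants: 9 atromentin
Product: 10 2-acetoxy-5-hydroxy-3,6-bis(4-hydroxyphenyl)-1,4-benzoquinone (target)
Conditions: iPr2NEt (2.0 equiv), THF–MeCN, −40 °C; AcCl (1.0 equiv), −40 → 0 °C; cold aq citric acid work-up
Reagents that add atoms: acetyl chloride, CC(=O)Cl
Why: O-acylation of a vinylogous carboxylate, in which two equivalents of the hindered amine are consumed by the two strongly acidic quinone enols alone, the resulting dianion is acylated faster than the neutral phenols and than the less electron-rich monoanion left after the first acetyl transfer, and the equivalence of the two enols makes any mono-acetate the target.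

Compound list
1 | ethoxyacetylene (ethoxyethyne) | CCOC#C | starting material
2 | 4-iodophenyl acetate | CC(=O)Oc1ccc(I)cc1 | starting material
3 | lithium ethoxyacetylide, EtOC≡CLi | CCOC#C[Li] | intermediate
4 | ethoxyethynylzinc chloride, EtOC≡CZnCl | CCOC#C[Zn]Cl | intermediate
5 | 4-(ethoxyethynyl)phenyl acetate | CCOC#Cc1ccc(OC(C)=O)cc1 | intermediate
6 | pentacarbonyliron, Fe(CO)5 | O=C=[Fe](=C=O)(=C=O)(=C=O)=C=O | starting material
7 | tricarbonyl[η4-2,5-diethoxy-3,6-bis(4-acetoxyphenyl)-1,4-benzoquinone]iron (iron bound to the C2=C3 and C5=C6 bonds; written as quinone and Fe(CO)3 joined by a dot) | CCOC1=C(c2ccc(OC(C)=O)cc2)C(=O)C(OCC)=C(c2ccc(OC(C)=O)cc2)C1=O.O=C=[Fe](=C=O)=C=O | intermediate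
8 | 2,5-diethoxy-3,6-bis(4-acetoxyphenyl)-1,4-benzoquinone | CCOC1=C(c2ccc(OC(C)=O)cc2)C(=O)C(OCC)=C(c2ccc(OC(C)=O)cc2)C1=O | intermediate
9 | atromentin, 2,5-dihydroxy-3,6-bis(4-hydroxyphenyl)-1,4-benzoquinone | OC1=C(c2ccc(O)cc2)C(=O)C(O)=C(c2ccc(O)cc2)C1=O | intermediate
10 | 2-acetoxy-5-hydroxy-3,6-bis(4-hydroxyphenyl)-1,4-benzoquinone | CC(=O)OC1=C(c2ccc(O)cc2)C(=O)C(O)=C(c2ccc(O)cc2)C1=O | target

Total step count: 4. Longest linear sequence: 4 steps (1 → 5 → 8 → 9 → 10).

Steps most likely to fail

Step 2. The iron may take up only one CO and give cyclopentadienone or ferrole complexes, the second alkyne may insert head to head, or the alkynyl C–O bond may be cleaved on iron. The fallback uses known chemistry, sets out from 2 and comes back to the route at 9. Miyaura borylation of 2 (B2pin2, PdCl2(dppf), KOAc, dioxane, 80 °C) should give 4-(4,4,5,5-tetramethyl-1,3,2-dioxaborolan-2-yl)phenyl acetate F1. Commercial tetrabromo-1,4-benzoquinone with NaOMe in MeOH should give 2,5-dibromo-3,6-dimethoxy-1,4-benzoquinone F2. A twofold Suzuki–Miyaura coupling of F2 with F1 (Pd(PPh3)4, anhydrous K3PO4, dioxane, 80 °C) should give 2,5-dimethoxy-3,6-bis(4-acetoxyphenyl)-1,4-benzoquinone F3. The saponification conditions of step 3 should then convert F3 into 9.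

Step 4. A second enol acetylation, acetyl transfer to the phenols, or hydrolytic loss of the labile enol acetate during isolation may erode the outcome. The fallback sets out from 9 and comes back at 10, and it masks the phenols before the acetyl group is introduced. Exhaustive silylation (TBSCl, imidazole, DMF) should give the tetrakis(tert-butyldimethylsilyl) ether of atromentin F4, which is not isolated. Its two silyl enol ethers are as labile as silyl esters and should fall off on stirring with AcOH in aqueous THF, leaving 2,5-dihydroxy-3,6-bis[4-(tert-butyldimethylsilyloxy)phenyl]-1,4-benzoquinone F5. Acetylation of its dianion in CH2Cl2 at −78 °C (iPr2NEt 2.0 equiv, AcCl 1.0 equiv) should give 2-acetoxy-5-hydroxy-3,6-bis[4-(tert-butyldimethylsilyloxy)phenyl]-1,4-benzoquinone F6; any bis-acetate can be returned to F5 with aqueous NaHCO3. HF·pyridine in THF at 0 °C is expected to remove the aryl silyl ethers and spare the acetate, giving 10.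

Step 1. Incomplete transmetallation would leave basic lithium acetylide that attacks the aryl acetate, and alkyne homocoupling or hydration of the ynol ether on work-up may also occur. The fallback sets out from 1 and comes back at 5. Compound 1 is converted with n-BuLi and Bu3SnCl into tributyl(ethoxyethynyl)stannane F7, which is distilled. F7 is then coupled with 2 under neutral Stille conditions (PdCl2(PPh3)2, Et4NCl, DMF, rt), so that no strongly basic species meets the ester.

Further compounds
F1 | step 2 | 4-(4,4,5,5-tetramethyl-1,3,2-dioxaborolan-2-yl)phenyl acetate | CC(=O)Oc1ccc(cc1)B1OC(C)(C)C(C)(C)O1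
F2 | step 2 | 2,5-dibromo-3,6-dimethoxy-1,4-benzoquinone | COC1=C(Br)C(=O)C(OC)=C(Br)C1=O
F3 | step 2 | 2,5-dimethoxy-3,6-bis(4-acetoxyphenyl)-1,4-benzoquinone | COC1=C(c2ccc(OC(C)=O)cc2)C(=O)C(OC)=C(c2ccc(OC(C)=O)cc2)C1=O
F4 | step 4 | 2,5-bis(tert-butyldimethylsilyloxy)-3,6-bis[4-(tert-butyldimethylsilyloxy)phenyl]-1,4-benzoquinone | CC(C)(C)[Si](C)(C)OC1=C(c2ccc(O[Si](C)(C)C(C)(C)C)cc2)C(=O)C(O[Si](C)(C)C(C)(C)C)=C(c2ccc(O[Si](C)(C)C(C)(C)C)cc2)C1=O
F5 | step 4 | 2,5-dihydroxy-3,6-bis[4-(tert-butyldimethylsilyloxy)phenyl]-1,4-benzoquinone | OC1=C(c2ccc(O[Si](C)(C)C(C)(C)C)cc2)C(=O)C(O)=C(c2ccc(O[Si](C)(C)C(C)(C)C)cc2)C1=O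
F6 | step 4 | 2-acetoxy-5-hydroxy-3,6-bis[4-(tert-butyldimethylsilyloxy)phenyl]-1,4-benzoquinone | CC(=O)OC1=C(c2ccc(O[Si](C)(C)C(C)(C)C)cc2)C(=O)C(O)=C(c2ccc(O[Si](C)(C)C(C)(C)C)cc2)C1=O
F7 | step 1 | tributyl(ethoxyethynyl)stannane | CCCC[Sn](CCCC)(CCCC)C#COCC
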